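**Plan**

1. Cuts: after removal of the two MOM groups, ring C is cut at two bonds at once, C3–C4 and O1–C8a, giving a ring A piece (C4 on C4a, bromine on C8a) and a ring B piece (C3, C2, O1).
2. Enabling feature: O1–C2–C3 is a latent aryl oxirane whose strained benzylic C3–O1 bond opens with inversion, and C4/C8a are a benzylic carbon and its ortho ring carbon, i.e. a 2-bromobenzyl nucleophile.
3. Forward: ring B is dressed from 2,6-dimethoxyphenol (bromination, branched prenylation, ortho-lithiation/chloroacetylation, oxirane); ring A comes from 3-bromo-4-methylphenol.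
4. The two pieces are joined and ring C is closed in one flask (formal 3+3 annulation: oxirane opening, then copper-mediated O-arylation); acid then frees both phenols.
5. Stereochemistry: C3 is set as the R carbinol by asymmetric transfer hydrogenation of the chloromethyl ketone, carried into the R oxirane and inverted once in the opening to give 3S.

Key step: step 8

Remark: chroman numbering is used (O1, C2, C3, C4, C4a, C5 to C8, C8a; ring B primed), and the 1,1-dimethylallyl group is named 2-methylbut-3-en-2-yl.

**Route**

Step 1
Reactants: 1 2,6-dimethoxyphenol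
Product: 2 1,3-dimethoxy-2-(methoxymethoxy)benzene
Conditions: NaH, MOMCl, THF, 0 °C to rt
Reagents that add atoms: chloromethyl methyl ether (MOMCl), COCCl
Why: Williamson etherification of the sodium phenoxide with the reactive α-chloro ether masks the future 3'-OH as an acetal that tolerates the organolithium, Grignard and copper chemistry to come.

Step 2
Reactants: 2 1,3-dimethoxy-2-(methoxymethoxy)benzene
Product: 3 1-bromo-2,4-dimethoxy-3-(methoxymethoxy)benzene
Conditions: NBS, MeCN, 0 °C to rt
Reagents that add atoms: N-bromosuccinimide (NBS), O=C1CCC(=O)N1Br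
Why: Electrophilic aromatic bromination goes ortho to one methoxy group and para to the other, because the central, twisted OMOM group activates its own para position far less, and one equivalent of NBS should stop at the monobromide.

Step 3
Reactants: 3 1-bromo-2,4-dimethoxy-3-(methoxymethoxy)benzene; 4 3-methylbut-2-en-1-ylboronic acid pinacol ester (prenyl-Bpin)
Product: 5 1,3-dimethoxy-2-(methoxymethoxy)-4-(2-methylbut-3-en-2-yl)benzene
Conditions: Pd(OAc)2 (3 mol%), 1,1'-bis(di-tert-butylphosphino)ferrocene (4 mol%), K3PO4, THF/H2O, 50 °C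
Reagents that add atoms: none
Why: Branched-selective (γ) Suzuki–Miyaura allyl–aryl coupling: the prenylboronate transmetalates with allylic transposition to put palladium on the tertiary carbon, and the bulky chelating bisphosphine blocks the free site needed for η1–η3–η1 isomerisation, so that reductive elimination from divalent palladium should give the 1,1-dimethylallyl arene.

Step 4
Reactants: 5 1,3-dimethoxy-2-(methoxymethoxy)-4-(2-methylbut-3-en-2-yl)benzene; 6 2-chloro-N-methoxy-N-methylacetamide
Product: 8 2-chloro-1-[2,4-dimethoxy-3-(methoxymethoxy)-5-(2-methylbut-3-en-2-yl)phenyl]ethan-1-one, via aryllithium 7 (not isolated)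
Conditions: n-BuLi, TMEDA, THF, 0 °C; then 6, −78 °C; then water
Reagents that add atoms: none
Why: Directed ortho-metalation occurs at the only ring position next to a methoxy group, and the aryllithium is acylated in a Weinreb ketone synthesis, the chelated tetrahedral adduct preventing a second addition.

Step 5
Reactants: 8 2-chloro-1-[2,4-dimethoxy-3-(methoxymethoxy)-5-(2-methylbut-3-en-2-yl)phenyl]ethan-1-one
Product: 10 (2R)-2-[2,4-dimethoxy-3-(methoxymethoxy)-5-(2-methylbut-3-en-2-yl)phenyl]oxirane, via chlorohydrin 9 (not isolated)
Conditions: RuCl[(S,S)-TsDPEN](p-cymene) (1 mol%), HCO2H/Et3N (5:2), EtOAc, rt; then aq NaOH, i-PrOH, 0 °C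
Reagents that add atoms: none
Why: Noyori–Ikariya asymmetric transfer hydrogenation, in which the hydride of the divalent ruthenium complex is delivered within the CH/π-organised six-membered transition state, is expected with the (S,S) catalyst to give the R chlorohydrin, as for other aryl chloromethyl ketones, without touching the isolated alkene; intramolecular Williamson closure at the CH2Cl carbon then leaves the new stereocentre untouched and gives the R oxirane.

Step 6
Reactants: 11 3-bromo-4-methylphenol
Product: 12 2-bromo-4-(methoxymethoxy)-1-methylbenzene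
Conditions: NaH, MOMCl, THF, 0 °C to rt
Reagents that add atoms: chloromethyl methyl ether (MOMCl), COCCl
Why: Williamson etherification as in step 1 protects the future 7-OH in the same way, so that one acid treatment frees both phenols at the end.

Step 7
Reactants: 12 2-bromo-4-(methoxymethoxy)-1-methylbenzene
Product: 13 2-bromo-1-(bromomethyl)-4-(methoxymethoxy)benzene
Conditions: NBS, AIBN (cat.), PhCF3, 80 °C
Reagents that add atoms: N-bromosuccinimide (NBS), O=C1CCC(=O)N1Br
Why: Wohl–Ziegler bromination: the radical chain abstracts a benzylic hydrogen, and the non-polar solvent and initiator disfavour ionic bromination of the ring.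

Step 8
Reactants: 13 2-bromo-1-(bromomethyl)-4-(methoxymethoxy)benzene; 10 (2R)-2-[2,4-dimethoxy-3-(methoxymethoxy)-5-(2-methylbut-3-en-2-yl)phenyl]oxirane
Product: 16 (3S)-3-[2,4-dimethoxy-3-(methoxymethoxy)-5-(2-methylbut-3-en-2-yl)phenyl]-7-(methoxymethoxy)-3,4-dihydro-2H-chromene, via benzylic Grignard reagent 14 (not isolated), via magnesium alkoxide 15 (not isolated)
Conditions: Mg, Et2O, 0 °C; then 10, CuI (10 mol%), THF, −40 to 0 °C; then t-BuOH (destroys excess 14), CuI (to 20 mol%), 1,10-phenanthroline, Cs2CO3, toluene, 110 °C
Reagents that add atoms: none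
Why: Magnesium inserts into the benzylic C–Br bond of 13 much faster than into the aryl C–Br bond and gives 14, whose benzylic carbon C4, aided by catalytic CuI, attacks the oxirane of 10 at the benzylic carbon C3 anti to the departing oxygen (invertive SN2 opening; the closest known type is the copper-catalysed, benzylic-selective opening of enantioenriched aryl oxiranes by Grignard reagents), so that strain release forms C3–C4 and unmasks O1 as the alkoxide 15. The same alkoxide is then arylated within the molecule by monovalent copper at the ortho C8a–Br bond (Ullmann-type etherification, as in the copper-catalysed cyclisation of 3-(2-bromoaryl)propan-1-ols to chromans), which closes ring C as a six-membered ring by C–O reductive elimination from a seven-membered aryl(alkoxo) metallacycle of trivalent copper. The C3 stereocentre is controlled by the substrate alone: the R configuration of the oxirane is inverted once, which gives 3S. The step needs attack at C3 and not at the oxirane CH2, and SN2 and not SN1 character; the first should be secured by the 2'- and 4'-methoxy groups, which polarise the benzylic C–O bond, and by the allyl-like reactivity of benzylic magnesium reagents, the second by low temperature, copper catalysis and the absence of a strong Lewis acid. The choice between the two bromine atoms of 13 rests on the sp3 against the sp2 C–Br bond, and the aryl bromide that survives is the handle for the ring closure.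

Step 9
Reactants: 16 (3S)-3-[2,4-dimethoxy-3-(methoxymethoxy)-5-(2-methylbut-3-en-2-yl)phenyl]-7-(methoxymethoxy)-3,4-dihydro-2H-chromene
Product: 17 (3S)-3-[3-hydroxy-2,4-dimethoxy-5-(2-methylbut-3-en-2-yl)phenyl]-3,4-dihydro-2H-chromen-7-ol (CNP0305994.1)
Conditions: HCl (conc., cat.), MeOH/THF, 45 °C
Reagents that add atoms: none
Why: Acid-catalysed acetal exchange with methanol removes both MOM groups as dimethoxymethane, while the C3 stereocentre, which is neither acidic nor ionisable, the aryl methyl ethers and the monosubstituted alkene should not be affected by dilute acid at this temperature.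

**Compound list**

1 | 2,6-dimethoxyphenol | COc1cccc(OC)c1O | starting material
2 | 1,3-dimethoxy-2-(methoxymethoxy)benzene | COCOc1c(OC)cccc1OC | intermediate
3 | 1-bromo-2,4-dimethoxy-3-(methoxymethoxy)benzene | COCOc1c(OC)ccc(Br)c1OC | intermediate
4 | 3-methylbut-2-en-1-ylboronic acid pinacol ester | CC(C)=CCB1OC(C)(C)C(C)(C)O1 | starting material
5 | 1,3-dimethoxy-2-(methoxymethoxy)-4-(2-methylbut-3-en-2-yl)benzene | C=CC(C)(C)c1ccc(OC)c(OCOC)c1OC | intermediate
6 | 2-chloro-N-methoxy-N-methylacetamide | CON(C)C(=O)CCl | starting material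
7 | [2,4-dimethoxy-3-(methoxymethoxy)-5-(2-methylbut-3-en-2-yl)phenyl]lithium | [Li]c1cc(C(C)(C)C=C)c(OC)c(OCOC)c1OC | intermediate
8 | 2-chloro-1-[2,4-dimethoxy-3-(methoxymethoxy)-5-(2-methylbut-3-en-2-yl)phenyl]ethan-1-one | O=C(CCl)c1cc(C(C)(C)C=C)c(OC)c(OCOC)c1OC | intermediate
9 | (1R)-2-chloro-1-[2,4-dimethoxy-3-(methoxymethoxy)-5-(2-methylbut-3-en-2-yl)phenyl]ethan-1-ol | C=CC(C)(C)c1cc([C@@H](O)CCl)c(OC)c(OCOC)c1OC | intermediate
10 | (2R)-2-[2,4-dimethoxy-3-(methoxymethoxy)-5-(2-methylbut-3-en-2-yl)phenyl]oxirane | C=CC(C)(C)c1cc([C@@H]2CO2)c(OC)c(OCOC)c1OC | intermediate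
11 | 3-bromo-4-methylphenol | Cc1ccc(O)cc1Br | starting material
12 | 2-bromo-4-(methoxymethoxy)-1-methylbenzene | Cc1ccc(OCOC)cc1Br | intermediate
13 | 2-bromo-1-(bromomethyl)-4-(methoxymethoxy)benzene | BrCc1ccc(OCOC)cc1Br | intermediate
14 | [2-bromo-4-(methoxymethoxy)phenyl]methylmagnesium bromide | Br[Mg]Cc1ccc(OCOC)cc1Br | intermediate
15 | bromomagnesium (2S)-3-[2-bromo-4-(methoxymethoxy)phenyl]-2-[2,4-dimethoxy-3-(methoxymethoxy)-5-(2-methylbut-3-en-2-yl)phenyl]propan-1-olate | C=CC(C)(C)c1cc([C@H](Cc2ccc(OCOC)cc2Br)CO[Mg]Br)c(OC)c(OCOC)c1OC | intermediate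
16 | (3S)-3-[2,4-dimethoxy-3-(methoxymethoxy)-5-(2-methylbut-3-en-2-yl)phenyl]-7-(methoxymethoxy)-3,4-dihydro-2H-chromene | C=CC(C)(C)c1cc([C@H]2COc3cc(OCOC)ccc3C2)c(OC)c(OCOC)c1OC | intermediate
17 | (3S)-3-[3-hydroxy-2,4-dimethoxy-5-(2-methylbut-3-en-2-yl)phenyl]-3,4-dihydro-2H-chromen-7-ol | C=CC(C)(C)c1cc([C@H]2COc3cc(O)ccc3C2)c(OC)c(O)c1OC | target

**Count and risks**

Total steps: 9. Longest linear sequence: 7 (steps 1, 2, 3, 4, 5, 8, 9).

Steps most likely to fail:

1. Step 8. Risk: heterolysis of the benzylic C3–O1 bond of the very electron-rich aryl oxirane before the C–C bond forms, which would cause loss of configurational purity and hydride shift to the arylacetaldehyde (Meinwald rearrangement) followed by carbonyl addition. Attack at the oxirane CH2 and slow copper-mediated arylation of a magnesium alkoxide are further risks. Fallback, setting out from 5 and coming back at 16: 5 is lithiated as in step 4 to aryllithium 7, which is trapped with ethylene oxide to give the arylethanol F1. TEMPO/PhI(OAc)2 in MeCN/water should oxidise it to the arylacetic acid F2. Activation as the mixed pivalic anhydride (PivCl, Et3N) and reaction with lithiated (4S)-4-benzyl-1,3-oxazolidin-2-one gives the N-acyl oxazolidinone F3. Evans alkylation of its sodium enolate (NaHMDS, THF, −78 °C) with 13, on the face opposite the benzyl group, is expected to give the (2S)-alkylated imide F4. LiBH4 in THF/MeOH releases the auxiliary and gives the (2S)-bromoaryl propanol F5, the protonated form of 15. CuI, 1,10-phenanthroline and Cs2CO3 in toluene at 110 °C then close ring C to 16. This sequence never places a leaving group on C3, so the ionisation problem does not arise.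

2. Step 3. Risk: isomerisation of the tertiary allylpalladium species to the primary one before reductive elimination (linear prenyl product), slow coupling at the ortho-methoxy aryl bromide, and protodeboronation of 4. Fallback, setting out from 3 and coming back at 5: palladium-catalysed α-arylation of isobutyraldehyde with 3 (Pd(OAc)2, rac-BINAP, Cs2CO3, 1,4-dioxane, 80 °C) should give the quaternary aldehyde F6. Wittig methylenation (Ph3PCH3Br, KOt-Bu, THF) then turns the formyl group into the vinyl group of 5. The regiochemical question disappears because the quaternary carbon is made at an enolate carbon that has no allylic isomer.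

3. Step 5. Risk: incomplete facial selectivity with the ortho-methoxy aryl ketone, displacement of chloride by formate or amine during the reduction, and acid- or silica-induced ring opening of the oxirane on isolation. Fallback, setting out from 8 and coming back at 10: NaBH4 in MeOH gives the racemic chlorohydrin F7, and aq NaOH closes it to the racemic oxirane F8. Jacobsen hydrolytic kinetic resolution with (R,R)-N,N'-bis(3,5-di-tert-butylsalicylidene)-1,2-cyclohexanediaminocobalt acetate, (salen)Co(OAc) with trivalent cobalt, and about half an equivalent of water is expected to hydrolyse the S oxirane faster. This leaves 10 after separation from the diol.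

**Further compounds**

F1 | step 8 | 2-[2,4-dimethoxy-3-(methoxymethoxy)-5-(2-methylbut-3-en-2-yl)phenyl]ethan-1-ol | C=CC(C)(C)c1cc(CCO)c(OC)c(OCOC)c1OC
F2 | step 8 | [2,4-dimethoxy-3-(methoxymethoxy)-5-(2-methylbut-3-en-2-yl)phenyl]acetic acid | C=CC(C)(C)c1cc(CC(=O)O)c(OC)c(OCOC)c1OC
F3 | step 8 | (4S)-4-benzyl-3-{[2,4-dimethoxy-3-(methoxymethoxy)-5-(2-methylbut-3-en-2-yl)phenyl]acetyl}-1,3-oxazolidin-2-one | C=CC(C)(C)c1cc(CC(=O)N2C(=O)OC[C@@H]2Cc2ccccc2)c(OC)c(OCOC)c1OC
F4 | step 8 | (4S)-4-benzyl-3-{(2S)-3-[2-bromo-4-(methoxymethoxy)phenyl]-2-[2,4-dimethoxy-3-(methoxymethoxy)-5-(2-methylbut-3-en-2-yl)phenyl]propanoyl}-1,3-oxazolidin-2-one | C=CC(C)(C)c1cc([C@H](Cc2ccc(OCOC)cc2Br)C(=O)N2C(=O)OC[C@@H]2Cc2ccccc2)c(OC)c(OCOC)c1OC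
F5 | step 8 | (2S)-3-[2-bromo-4-(methoxymethoxy)phenyl]-2-[2,4-dimethoxy-3-(methoxymethoxy)-5-(2-methylbut-3-en-2-yl)phenyl]propan-1-ol | C=CC(C)(C)c1cc([C@H](Cc2ccc(OCOC)cc2Br)CO)c(OC)c(OCOC)c1OC
F6 | step 3 | 2-[2,4-dimethoxy-3-(methoxymethoxy)phenyl]-2-methylpropanal | CC(C)(C=O)c1ccc(OC)c(OCOC)c1OC
F7 | step 5 | racemic 2-chloro-1-[2,4-dimethoxy-3-(methoxymethoxy)-5-(2-methylbut-3-en-2-yl)phenyl]ethan-1-ol | C=CC(C)(C)c1cc(C(O)CCl)c(OC)c(OCOC)c1OC
F8 | step 5 | racemic 2-[2,4-dimethoxy-3-(methoxymethoxy)-5-(2-methylbut-3-en-2-yl)phenyl]oxirane | C=CC(C)(C)c1cc(C2CO2)c(OC)c(OCOC)c1OC
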